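Take two stretches of readings, one from the maple run and one from the oak run, and compare them by hand before letting anything be fitted.

| flask | L | Z | J | time |
|---|---|---|---|---|
| maple | 250 mM | 250 mM | 2.50 mM |  |
| oak | 150 mM | 150 mM | 2.50 mM |  |
| ash | 250 mM | 250 mM | 5.00 mM |  |
| elm | 250 mM | 120 mM | 2.50 mM |  |
| birch | 250 mM | 38.0 mM | 2.50 mM | 4.7 min |

| maple run: time / min | maple run: [E] / mM | oak run: time / min | oak run: [E] / mM | ash run: time / min | ash run: [E] / mM | elm run: time / min | elm run: [E] / mM |
|---|---|---|---|---|---|---|---|
| 0.17 | 4.3 | 0.17 | 2.6 | 0.17 | 12.8 | 0.17 | 2.4 |
| 0.51 | 9.6 | 0.51 | 10.9 | 0.51 | 39.0 | 0.51 | 7.9 |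
| 0.98 | 24.7 | 0.98 | 18.0 | 0.98 | 83.2 | 0.98 | 18.8 |
| 1.6 | 48.3 | 1.6 | 32.3 | 1.6 | 141.2 | 1.6 | 29.3 |
| 2.2 | 73.7 | 2.2 | 43.5 | 2.2 | 184.2 | 2.2 | 43.9 |
| 3.0 | 111.7 | 3.0 | 60.0 | 3.0 | 226.2 | 3.0 | 62.0 |
| 3.8 | 143.1 | 3.8 | 76.9 | 3.8 | 245.1 | 3.8 | 79.2 |
| 4.7 | 172.5 | 4.7 | 93.7 | 4.7 | 248.5 | 4.7 | 93.2 |

(standard deviation of a reading: 0.8 mM)

- Overall: L + Z -> E, with J as catalyst.
- Constant volume, constant temperature.
- A reading of a species includes what of it is bound.
- "The second partner" is Z.
- An order is taken over about fifteen percent of the charge, up and down.

- the power of [Z] that the first rate follows, about the charge of the maple run; measure it at two percent of L made into E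
- the power of [L] that the first rate follows, about the charge of the maple run; measure it at two percent of L made into E (one fixed amount of E, the same in the runs compared)
- the oak run starts with 100 mM less of L and of Z than the maple run, and with no E. Compared where both hold the same amount of L, once fifteen percent of what the oak run was charged with has turned into E, is the oak run faster, slower or alike (within a tenth)?
- E in the birch run at 4.7 min, as a share of the L charged
- which of these the readings show (the product kills the catalyst / the product binds the substrate / the product decays / the second partner is lost by itself / the product speeds the reaction)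

In the maple and oak runs L and Z are charged equal and used one for one, so each run keeps L equal to Z. Both also carry the same J. Now pick the oak stretch between 0.51 min and 2.2 min, whose middle holds 27.2 mM of E and so 123 mM of L. Pick the maple stretch between 3.0 min and 3.8 min, whose middle holds 127 mM of E and so 123 mM of L. The two flasks then match in L, Z and J and differ in E.

The oak stretch reads 19.3 mM/min, and the maple stretch reads 39.2 mM/min, so the maple run is faster than the oak run, by about twice. We freeze L and Z at this point and suppose that the rate has two parts: a catalyst rate, and a product rate that grows in proportion to E, which is autocatalysis. The difference gives the product rate per mM of E as 0.199 /min. Taking that share out of the oak reading leaves a catalyst rate of 13.9 mM/min.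

The ratio of the two rates is E over the crossover amount, the E at which the product rate equals the catalyst rate, read here as 69.6 mM at this L and Z. Our reckoning therefore says that the oak run is slower at matched L, with a ratio near 0.492. The birch run has Z as its limiting reagent, which caps its share at 15.2%. Its L and Z differ from those of the matched point, so the crossover carries over to the birch run as an estimate; its 38.0 mM of Z is less than that estimate, so we expect its E to stay below the crossover.

The forecast gave 0.35 for the order in Z, −0.2 for the order in L, slower for the oak run, 12.3% for the birch run and "the product speeds the reaction", holding that “the acceleration follows E, not time or substrate”.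

The flask gives 0.13 for Z, 0.31 for L, slower for the oak run, 11.9% for the birch run and "the product speeds the reaction".

    J + L ⇌ JL, settled at all times (56.30 /M)
    J + Z ⇌ JZ, settled at all times (70.70 /M)
    JL + JZ → E + 2 J (11520 /M/min)
    L + Z + E → 2 E (13.32 /M²/min)

The last step, in which E helps L and Z to make more E, is our product rate, and the oak and maple pair proves it: the rate of the oak run over the maple run at equal L is 0.49 with that step and 1.0 without it. On our stretches the maple run stood at 1.82 of the crossover and the oak run at 0.391. At 4.7 min the birch run holds 29.9 mM of E, less than the crossover estimate, and without the step its share of L is still 11.0%.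

The numbers in the tables were generated by integration for substances that don't exist, and the scatter is random.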